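**Plan**

- Numbering: upper flavan unit rings A, C, B with unprimed atoms; lower unit rings D, F, E with primed atoms (the primed numbers are also used for the monomeric lower-unit intermediates).
- Disconnection: with the benzyl ethers, the C3 acetate and a C8' bromide stripped off, ring C is cut at C2–C3 and C4–C4a. This is possible because O1=C2 together with the C8a–C4a bond of ring A is a 2-oxadiene, and C3=C4, carrying the C3 oxygen and the cation-stabilising ring D on C4, is its 2π partner.
- Fragments: a methyl aryl acetal (rings A and B, cut at the acetal C–O bond into 3,5-bis(benzyloxy)phenol and 3,4,5-tris(benzyloxy)benzaldehyde) and an (E)-enol acetate on C6' of benzylated 8'-bromo-(+)-gallocatechin, cut at the vinyl C–C bond back to the C6' aldehyde.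
- Forward: rings D, F and E come intact from (+)-gallocatechin and are elaborated at C6' (benzylation, C8' bromination, C6' formylation, homologation, enol acetylation). Rings A and B are joined through the acetal. Ring C is the only ring made, in the annulation. Acetate cleavage and hydrogenolysis finish.
- Stereochemistry: C2' and C3' come from (+)-gallocatechin. C2, C3 and C4 arise together in the annulation, 3,4-trans from the (E)-alkene and 2,4-cis from the endo, all-equatorial closure. Their sense relative to the lower unit is not biased by the substrate; it is secured by separating the two all-trans adducts, which are diastereomers because the lower unit is enantiopure.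

Key step: step 9

Assumption: the target is read as (2R,3S,4R) in the upper and (2'R,3'S) in the lower unit, so both units have the 2,3-trans configuration of (+)-gallocatechin and the C4 aryl group is trans to the C3 hydroxyl.

**Route**

Step 1
Reactants: 1 (+)-gallocatechin
Product: 2 penta-O-benzyl-(+)-gallocatechin (benzyl ethers on the two ring D and three ring E phenols; C3' hydroxyl free; 2'R,3'S)
Conditions: BnBr (5.5 equiv), K2CO3, DMF, 0 °C to rt, argon
Reagents that add atoms: benzyl bromide, BrCc1ccccc1
Why: Williamson etherification under carbonate alkylates the five phenols and not the less acidic secondary alcohol, as is routine for catechins, and the mild base at low temperature should leave C2' unepimerised.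

Step 2
Reactants: 2 penta-O-benzyl-(+)-gallocatechin
Product: 3 hexa-O-benzyl-(+)-gallocatechin (C3' benzyl ether)
Conditions: NaH, BnBr, nBu4NI (cat.), THF–DMF, 0 °C to rt
Reagents that add atoms: benzyl bromide, BrCc1ccccc1
Why: Williamson etherification of the secondary sodium alkoxide is standard for O-benzylated flavan-3-ols; with every phenol capped no quinone methide can form, so C2' and C3' are not at risk.

Step 3
Reactants: 3 hexa-O-benzyl-(+)-gallocatechin
Product: 4 8'-bromo-hexa-O-benzylgallocatechin (bromine on ring D between O1' and the C7' ether)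
Conditions: NBS (1.0 equiv), CH2Cl2, −78 to 0 °C, dark
Reagents that add atoms: N-bromosuccinimide, O=C1CCC(=O)N1Br
Why: Electrophilic aromatic bromination takes place on the phloroglucinol-type ring D, and C8' (next to the tied-back ring oxygen O1') reacts before C6' (between two freely rotating benzyl ethers), the selectivity known for benzylated catechins.

Step 4
Reactants: 4 8'-bromo-hexa-O-benzylgallocatechin
Product: 6 8'-bromo-6'-formyl-hexa-O-benzylgallocatechin, via iminium salt 5 (not isolated)
Conditions: POCl3, DMF, ClCH2CH2Cl, 0 to 60 °C; then aq NaOAc, rt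
Reagents that add atoms: N,N-dimethylformamide, CN(C)C=O; water, O
Why: Vilsmeier–Haack formylation can only enter at C6' once C8' is blocked, ring D still being activated by two ortho and one para oxygen while ring E is a much poorer nucleophile, and buffered hydrolysis of the iminium salt spares the benzyl ethers.

Step 5
Reactants: 6 8'-bromo-6'-formyl-hexa-O-benzylgallocatechin
Product: 8 (8'-bromo-hexa-O-benzylgallocatechin-6'-yl)acetaldehyde, via enol ether 7 (not isolated)
Conditions: Ph3P(CH2OMe)Cl, KOtBu, THF, 0 °C to rt; then 1 M aq HCl, THF, rt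
Reagents that add atoms: (methoxymethyl)triphenylphosphonium chloride, COC[P+](c1ccccc1)(c1ccccc1)c1ccccc1.[Cl-]; water, O
Why: Wittig methoxymethylenation followed by acid hydrolysis of the enol ether is the standard one-carbon homologation of aryl aldehydes, including 2,6-dialkoxybenzaldehydes; both enol ether isomers converge on the same aldehyde and dilute acid leaves benzyl ethers and the aryl bromide alone.

Step 6
Reactants: 8 (8'-bromo-hexa-O-benzylgallocatechin-6'-yl)acetaldehyde
Product: 9 (E)-2-(8'-bromo-hexa-O-benzylgallocatechin-6'-yl)vinyl acetate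
Conditions: Ac2O, Et3N, DMAP (cat.), CH2Cl2, 0 °C to rt, aldehyde added slowly; chromatography on Et3N-deactivated silica to remove any (Z)-isomer
Reagents that add atoms: acetic anhydride, CC(=O)OC(C)=O
Why: Enol acetylation (O-acylation of the aldehyde enolate by the acylpyridinium ion) is facile for arylacetaldehydes because the α-hydrogens are benzylic, and the enolate with oxygen trans to the bulky di-ortho-substituted aryl group should be favoured, so the (E)-acetate is expected to predominate.

Step 7
Reactants: 10 3,4,5-tris(benzyloxy)benzaldehyde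
Product: 11 3,4,5-tris(benzyloxy)benzaldehyde dimethyl acetal
Conditions: HC(OMe)3, TsOH·H2O (cat.), MeOH–CH2Cl2, rt; Et3N quench
Reagents that add atoms: trimethyl orthoformate, COC(OC)OC; methanol, CO
Why: Acid-catalysed acetalisation with the orthoformate as methoxy source and water scavenger is general for electron-rich benzaldehydes.

Step 8
Reactants: 11 3,4,5-tris(benzyloxy)benzaldehyde dimethyl acetal; 12 3,5-bis(benzyloxy)phenol
Product: 14 methyl 3,5-bis(benzyloxy)phenyl acetal of 3,4,5-tris(benzyloxy)benzaldehyde (racemic at the acetal carbon), via chloro ether 13 (not isolated)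
Conditions: AcCl (1.1 equiv), SOCl2 (cat.), CH2Cl2, 0 °C to rt, evaporate; then 12, NaH, THF–DMF, 0 °C; chromatography on Et3N-deactivated silica
Reagents that add atoms: none
Why: Acetyl chloride cleaves the dimethyl acetal to the α-chloro ether, and the preformed sodium phenoxide displaces chloride at oxygen as phenoxides do with chloromethyl ethers (Williamson-type O-alkylation), the hard phenoxide in a polar medium disfavouring C-alkylation of the phloroglucinol ring.

Step 9
Reactants: 9 (E)-2-(8'-bromo-hexa-O-benzylgallocatechin-6'-yl)vinyl acetate; 14 methyl 3,5-bis(benzyloxy)phenyl acetal of 3,4,5-tris(benzyloxy)benzaldehyde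
Product: 17 3-acetate of the undeca-O-benzyl-8'-bromo derivative of the target (2R,3S,4S; 2'R,3'S), via oxocarbenium ion 15 (not isolated), via benzylic cation 16 (not isolated)
Conditions: SnCl4 (1.2 equiv), 14 (1.5 equiv), CH2Cl2, −78 °C; Et3N then aq NaHCO3 quench; chromatographic separation of the two facial diastereomers
Reagents that add atoms: none
Why: Proposed new method: SnCl4 binds the methoxy oxygen of 14 and ionises it to the aryl oxocarbenium ion 15; the enol acetate 9 attacks C2 through its acetoxy-bearing carbon (C2–C3 bond) because the charge then develops on the carbon carrying the 2,4,6-trioxygenated ring D (cation 16, which the neighbouring acetate can bridge as a dioxolanylium ion) and not on an acyloxy-substituted carbon, and ring A closes on that carbon through a position ortho to O1 (C4–C4a bond) with loss of a proton. The closest known reaction is the oxa-Povarov reaction, the SnCl4-promoted formal inverse-electron-demand hetero-Diels–Alder reaction of aryl 2-oxadiene oxocarbenium ions from methyl aryl acetals with styrenes and cyclic alkenes, which gives 2,4-cis-chromans; enol esters have not been used as the 2π partner, nor has a partner carrying a remote stereogenic unit. Ring C, the only ring formed, closes by a six-membered Friedel–Crafts alkylation that is 6-endo with respect to the attacking arene bond C4a–C8a and exo with respect to the cationic carbon. C2 and C3 are set in the first bond formation, where the (E)-alkene geometry and the endo approach place the C2 aryl group and the C3 acetate trans; C4 is set in the ring closure, where ring D takes the equatorial position of a chair-like transition state and enters anti to the participating acetate (3,4-trans, 2,4-cis). The step needs regioselectivity of the enol ester, secured by the three oxygen donors of ring D, and site selectivity on the arenes, secured by the C8' bromide on the only free position of ring D and by the symmetry of ring A, whose two ortho carbons are equivalent. It also needs the (2R,3S,4S) sense relative to C2'/C3', which the remote lower unit cannot be expected to impose: both all-trans adducts should form, they are diastereomers because the lower unit is enantiopure, and 17 is separated from its facial isomer by chromatography.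

Step 10
Reactants: 17 3-acetate of the undeca-O-benzyl-8'-bromo derivative of the target
Product: 18 undeca-O-benzyl-8'-bromo derivative of the target (C3 hydroxyl free)
Conditions: NaOMe (0.3 equiv), MeOH–THF, rt
Reagents that add atoms: none
Why: Zemplén transesterification removes the secondary acetate as methyl acetate, and benzyl ethers, the aryl bromide, the interflavan bond and all stereocentres are stable to methoxide once no phenol is free.

Step 11
Reactants: 18 undeca-O-benzyl-8'-bromo derivative of the target
Product: 19 target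
Conditions: H2 (1 atm), Pd(OH)2 on carbon, Et3N (1.1 equiv), THF–MeOH–H2O, rt; filtration and lyophilisation under argon
Reagents that add atoms: none
Why: Catalytic hydrogenolysis cleaves the eleven benzyl ethers and, by hydrodehalogenation, the C8' bromide in one operation without touching a stereocentre, the amine taking up HBr so that the acid-labile interflavan bond is not exposed.

**Compound list**

1 | (+)-gallocatechin | Oc1cc(O)c2C[C@H](O)[C@@H](c3cc(O)c(O)c(O)c3)Oc2c1 | starting material
2 | penta-O-benzyl-(+)-gallocatechin, C3' hydroxyl free | c1c(OCc5ccccc5)cc2c(c1OCc5ccccc5)C[C@H](O)[C@@H](c1cc(OCc5ccccc5)c(OCc5ccccc5)c(OCc5ccccc5)c1)O2 | intermediate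
3 | hexa-O-benzyl-(+)-gallocatechin | c1c(OCc5ccccc5)cc2c(c1OCc5ccccc5)C[C@H](OCc5ccccc5)[C@@H](c1cc(OCc5ccccc5)c(OCc5ccccc5)c(OCc5ccccc5)c1)O2 | intermediate
4 | 8'-bromo-hexa-O-benzylgallocatechin | c1c(OCc5ccccc5)c(Br)c2c(c1OCc5ccccc5)C[C@H](OCc5ccccc5)[C@@H](c1cc(OCc5ccccc5)c(OCc5ccccc5)c(OCc5ccccc5)c1)O2 | intermediate
5 | C6' N,N-dimethyliminium chloride of 4 (not isolated) | C[N+](C)=Cc1c(OCc5ccccc5)c(Br)c2c(c1OCc5ccccc5)C[C@H](OCc5ccccc5)[C@@H](c1cc(OCc5ccccc5)c(OCc5ccccc5)c(OCc5ccccc5)c1)O2.[Cl-] | intermediate
6 | 8'-bromo-6'-formyl-hexa-O-benzylgallocatechin | O=Cc1c(OCc5ccccc5)c(Br)c2c(c1OCc5ccccc5)C[C@H](OCc5ccccc5)[C@@H](c1cc(OCc5ccccc5)c(OCc5ccccc5)c(OCc5ccccc5)c1)O2 | intermediate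
7 | C6' 2-methoxyvinyl enol ether, E/Z mixture (not isolated) | COC=Cc1c(OCc5ccccc5)c(Br)c2c(c1OCc5ccccc5)C[C@H](OCc5ccccc5)[C@@H](c1cc(OCc5ccccc5)c(OCc5ccccc5)c(OCc5ccccc5)c1)O2 | intermediate
8 | (8'-bromo-hexa-O-benzylgallocatechin-6'-yl)acetaldehyde | O=CCc1c(OCc5ccccc5)c(Br)c2c(c1OCc5ccccc5)C[C@H](OCc5ccccc5)[C@@H](c1cc(OCc5ccccc5)c(OCc5ccccc5)c(OCc5ccccc5)c1)O2 | intermediate
9 | (E)-2-(8'-bromo-hexa-O-benzylgallocatechin-6'-yl)vinyl acetate | CC(=O)O/C=C/c1c(OCc5ccccc5)c(Br)c2c(c1OCc5ccccc5)C[C@H](OCc5ccccc5)[C@@H](c1cc(OCc5ccccc5)c(OCc5ccccc5)c(OCc5ccccc5)c1)O2 | intermediate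
10 | 3,4,5-tris(benzyloxy)benzaldehyde | O=Cc1cc(OCc2ccccc2)c(OCc2ccccc2)c(OCc2ccccc2)c1 | starting material
11 | 3,4,5-tris(benzyloxy)benzaldehyde dimethyl acetal | COC(OC)c1cc(OCc2ccccc2)c(OCc2ccccc2)c(OCc2ccccc2)c1 | intermediate
12 | 3,5-bis(benzyloxy)phenol | Oc1cc(OCc2ccccc2)cc(OCc2ccccc2)c1 | starting material
13 | α-chloro-3,4,5-tris(benzyloxy)benzyl methyl ether, racemic (not isolated) | COC(Cl)c1cc(OCc2ccccc2)c(OCc2ccccc2)c(OCc2ccccc2)c1 | intermediate
14 | methyl 3,5-bis(benzyloxy)phenyl acetal of 3,4,5-tris(benzyloxy)benzaldehyde, racemic | COC(Oc1cc(OCc5ccccc5)cc(OCc5ccccc5)c1)c1cc(OCc5ccccc5)c(OCc5ccccc5)c(OCc5ccccc5)c1 | intermediate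
15 | [3,5-bis(benzyloxy)phenyl][3,4,5-tris(benzyloxy)benzylidene]oxonium ion, counter-ion [SnCl4(OMe)]− (not isolated) | C(c5ccccc5)Oc1cc(OCc5ccccc5)cc(c1)[O+]=Cc1cc(OCc5ccccc5)c(OCc5ccccc5)c(OCc5ccccc5)c1 | intermediate
16 | open-chain C4 benzylic cation with the C2–C3 bond formed (not isolated) | C(c5ccccc5)Oc1cc(OCc5ccccc5)cc(c1)O[C@H](c1cc(OCc5ccccc5)c(OCc5ccccc5)c(OCc5ccccc5)c1)[C@@H](OC(C)=O)[CH+]c1c(OCc5ccccc5)c(Br)c2c(c1OCc5ccccc5)C[C@H](OCc5ccccc5)[C@@H](c1cc(OCc5ccccc5)c(OCc5ccccc5)c(OCc5ccccc5)c1)O2 | intermediate
17 | 3-acetate of the undeca-O-benzyl-8'-bromo derivative of the target | C(c5ccccc5)Oc1cc(OCc5ccccc5)c2c(c1)O[C@H](c1cc(OCc5ccccc5)c(OCc5ccccc5)c(OCc5ccccc5)c1)[C@@H](OC(C)=O)[C@@H]2c1c(OCc5ccccc5)c(Br)c2c(c1OCc5ccccc5)C[C@H](OCc5ccccc5)[C@@H](c1cc(OCc5ccccc5)c(OCc5ccccc5)c(OCc5ccccc5)c1)O2 | intermediate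
18 | undeca-O-benzyl-8'-bromo derivative of the target, C3 hydroxyl free | C(c5ccccc5)Oc1cc(OCc5ccccc5)c2c(c1)O[C@H](c1cc(OCc5ccccc5)c(OCc5ccccc5)c(OCc5ccccc5)c1)[C@@H](O)[C@@H]2c1c(OCc5ccccc5)c(Br)c2c(c1OCc5ccccc5)C[C@H](OCc5ccccc5)[C@@H](c1cc(OCc5ccccc5)c(OCc5ccccc5)c(OCc5ccccc5)c1)O2 | intermediate
19 | target | Oc1cc(O)c2c(c1)O[C@H](c1cc(O)c(O)c(O)c1)[C@@H](O)[C@@H]2c1c(O)cc2c(c1O)C[C@H](O)[C@@H](c1cc(O)c(O)c(O)c1)O2 | target

**Step count and risks**

Total: 11 steps. Longest linear sequence: 9 steps (steps 1–6, 9, 10, 11); the acetal branch (steps 7 and 8) joins at step 9.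

Steps most likely to fail:

1. Step 9 (the proposed new method). The oxocarbenium ion may be attacked by the aryl-bearing alkene carbon (enol-ester polarity winning over the twisted ring D); the acetal may self-condense by Friedel–Crafts attack of ring A of a second molecule; and the absence of facial discrimination costs up to half of the material. The fallback is the known Lewis-acid coupling of a C4-activated flavan with a flavan nucleophile and sets out from 2 and 4. DDQ and 2-ethoxyethanol in CH2Cl2 oxidise C4 of 2 to (2R,3S,4S)-4-(2-ethoxyethoxy)-penta-O-benzylgallocatechin F1. Ac2O, pyridine and DMAP give its 3-acetate F2. TMSOTf in CH2Cl2 at −78 °C ionises F2 at C4 in the presence of an excess of 4, whose bromide leaves only C6' free, and the 3-acetate steers the nucleophile to the opposite face. The product is 17, where the route is rejoined, now with both units of fixed absolute configuration.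

2. Step 6. The O-acylation may show poor E/Z selectivity, and the arylacetaldehyde may be lost to aldol self-condensation under the amine. The fallback sets out from 6. Boron–Wittig olefination with lithiated bis(pinacolatoboryl)methane (CH2(Bpin)2, lithium 2,2,6,6-tetramethylpiperidide, THF, −78 °C to rt) gives the (E)-alkenyl pinacol boronate F3. KHF2 in aqueous methanol gives the potassium (E)-alkenyltrifluoroborate F4. Copper-catalysed oxidative C–O coupling with acetic acid (CuBr, DMAP, 4 Å sieves, O2, CH2Cl2) forms the enol ester with retention of alkene geometry and comes back to the route at 9, bypassing 7 and 8.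

3. Step 4. Substitution at the doubly flanked C6' position may be slow, so that the temperature needed begins to cleave benzyl ethers. The fallback sets out from 4. N-Iodosuccinimide with catalytic CF3CO2H in CH2Cl2 gives the 8'-bromo-6'-iodo compound F5. iPrMgCl·LiCl in THF at −40 °C exchanges only the iodide and gives the arylmagnesium chloride F6. DMF followed by aqueous NH4Cl then returns to the route at 6.

Further compounds
F1 | step 9 | (2R,3S,4S)-4-(2-ethoxyethoxy)-penta-O-benzylgallocatechin | c1c(OCc5ccccc5)cc2c(c1OCc5ccccc5)[C@H](OCCOCC)[C@H](O)[C@@H](c1cc(OCc5ccccc5)c(OCc5ccccc5)c(OCc5ccccc5)c1)O2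
F2 | step 9 | 3-acetate of F1 | c1c(OCc5ccccc5)cc2c(c1OCc5ccccc5)[C@H](OCCOCC)[C@H](OC(C)=O)[C@@H](c1cc(OCc5ccccc5)c(OCc5ccccc5)c(OCc5ccccc5)c1)O2
F3 | step 6 | (E)-2-(8'-bromo-hexa-O-benzylgallocatechin-6'-yl)vinylboronic acid pinacol ester | CC1(C)OB(/C=C/c2c(OCc5ccccc5)c(Br)c3c(c2OCc5ccccc5)C[C@H](OCc5ccccc5)[C@@H](c2cc(OCc5ccccc5)c(OCc5ccccc5)c(OCc5ccccc5)c2)O3)OC1(C)C
F4 | step 6 | potassium (E)-2-(8'-bromo-hexa-O-benzylgallocatechin-6'-yl)vinyltrifluoroborate | [K+].F[B-](F)(F)/C=C/c1c(OCc5ccccc5)c(Br)c2c(c1OCc5ccccc5)C[C@H](OCc5ccccc5)[C@@H](c1cc(OCc5ccccc5)c(OCc5ccccc5)c(OCc5ccccc5)c1)O2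
F5 | step 4 | 8'-bromo-6'-iodo-hexa-O-benzylgallocatechin | Ic1c(OCc5ccccc5)c(Br)c2c(c1OCc5ccccc5)C[C@H](OCc5ccccc5)[C@@H](c1cc(OCc5ccccc5)c(OCc5ccccc5)c(OCc5ccccc5)c1)O2
F6 | step 4 | (8'-bromo-hexa-O-benzylgallocatechin-6'-yl)magnesium chloride | Cl[Mg]c1c(OCc5ccccc5)c(Br)c2c(c1OCc5ccccc5)C[C@H](OCc5ccccc5)[C@@H](c1cc(OCc5ccccc5)c(OCc5ccccc5)c(OCc5ccccc5)c1)O2
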